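Tetralin numbering is used in the prose: C1 carries the aryl group, C2 and C3 the hydroxymethyl arms, C4 is the CH2, and ring A runs C4a, C5 (H), C6 (OMe), C7 (O), C8 (O), C8a. Names of the lactones use naphtho[2,3-c]furanone locants (C9 = tetralin C1, C9a = C2, C3a = C3, C3 = acetal carbon).

## Analysis of the target

Compound 28 is a 1-aryltetralin cyclolignan. Ring A is a benzene ring with a hydrogen at C5, a methoxy group at C6 and a free catechol at C7/C8. Ring B (C1–C4) is the saturated six-membered ring fused to it, with a 3,4,5-trimethoxyphenyl ring on C1, hydroxymethyl arms on C2 and C3 and a methylene at C4. The three contiguous stereocentres are (1S,2R,3S): the aryl group is trans to the C2 arm and the two arms are cis to each other. None of them can be epimerised in the target, and the 2,3-cis arrangement is not the relaxed all-trans one, so each has to be set kinetically and then left untouched. The catechol is oxidised easily and should be unmasked last. C1 is para to the C6 methoxy group and ortho to O8, so an oxygen leaving group on C1 ionises under mild acid, which is a liability for handling and an opening for C–C bond formation. The hard points are the fully substituted ring A with a single free CH, the crowding between the C1 aryl group and O8, and absolute control of the cis pair. The strategy rests on two observations: C1 and C4 are the two benzylic carbons of ring A, that is the termini of an o-quinodimethane, and the cis C2/C3 pair with its one-carbon arms is the α,β-pair of a butenolide whose carbonyl and γ-carbon are those arms at a higher oxidation level.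

## Retrosynthetic reasoning

**Catechol and diol last.** Target 28 is traced back to its bis(benzyl ether) 27, so that one hydrogenolysis frees O7 and O8 together and nothing else in 27 is reducible. The two arms of 27 are then folded into one cis-fused γ-lactone acetal, 26: the C2 arm is the lactone carbonyl and the C3 arm is the acetal carbon. Exhaustive hydride reduction returns the diol and releases the auxiliary alcohol 19. This keeps the cis relationship locked in a ring through all earlier steps.

**The C1–aryl bond.** The bond from C1 to the pendant ring is cut next, because ring A makes a cation at C1 (24) unusually accessible and the cut leaves a C1 carbinol, 22. The nucleophile is 2,6-dimethoxyphenol 23, which reacts para to its hydroxyl group; O-methylation of the resulting phenol 25 then gives the 3,4,5-trimethoxy pattern of 26. An aryl organometallic was set aside for this bond because it would attack the lactone, and reducing the lactone first would place two free alcohols beside the C1 cation. With a phenol as nucleophile neither O7 nor O8 has to be free, so both carry the same benzyl group from the first step. The forward reaction has to deliver the arene to the face of C1 anti to the lactone on C2, which gives the 1,2-trans relationship.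

**The key disconnection.** In 22 the bonds C1–C2 and C3–C4 are cut together. This gives the hydroxy-o-quinodimethane 21 and the butenolide 20. Dienol 21 is not a storable compound; it comes from the benzocyclobutenol 16 by thermal ring opening. The gain is ring B, two C–C bonds, and C2 and C3 with absolute control from the acetal stereocentre of 20. Alcohol 16 may be racemic because its stereocentre vanishes in 21, and the configuration of the C1 carbinol in 22 is irrelevant because C1 is planarised in 24.

**The four-membered ring.** Alcohol 16 comes from ketone 15 by reduction, and 15 from its dimethyl acetal 14. Both bonds of the cyclobutene are cut in 14, giving the aryne 13 and 1,1-dimethoxyethene 12. The benzyloxy group next to the triple bond of 13 polarises it, so the nucleophilic CH2 of 12 should bond to the distal aryne carbon and the acetal carbon should end up beside O8, as 16 requires.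

**The aryne precursor.** Aryne 13 is generated from the ortho-silylaryl triflate 11. The triflate oxygen is the phenol oxygen of 4, which stands where the formyl group of aldehyde 2 stood, by Dakin-type oxidation through formate 3. The silyl group is put on the only free ortho carbon by carbamate-directed lithiation (5 to 9 through 6, 7 and 8) and the carbamate is then exchanged for the triflate through phenol 10. Aldehyde 2 is the bis(benzyl ether) of commercial 1, which already holds the three contiguous oxygens with the methoxy group in place.

**The dienophile.** Butenolide 20 is the acetal of racemic 5-hydroxyfuranone 18 with (+)-menthol 19, and 18 comes from furfural 17 by dye-sensitised photooxygenation. The acetal centre epimerises under acid, so crystallisation can collect the material as the (5S) isomer.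

## Alternatives that were turned down

**Alternative 1:** Radical annulation. The disconnection is at C2–C3 and at the lactone O–CH2 bond. The iodomalonate A1 already carries both aryl groups on C1 and an allyl group on C4a. Its malonyl radical at C2 would add 6-exo to the internal allyl carbon, the primary radical would take iodine from a second molecule of A1, and the cis ester would displace iodide to give the lactone ester A2.
- For: the C1–aryl bond exists before ring closure, so there is no late arylation beside a lactone. The lactone can only close cis, so the C2/C3 relationship is as secure as in the chosen route. The conditions are neutral.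
- Against: A1 needs C1 as a single enantiomer before the key step, at a carbon bearing a malonate and two aryl groups, one of them flanked by O8 and the allyl group. The allyl group must reach C4a, which is para to O7 and ortho to no oxygen, so the Claisen rearrangement has to pass through two occupied ortho positions. The cyclisation relays C1 to C3 by 1,3-induction in a 6-exo closure, which is slower than a 5-exo one and open to 7-endo closure and to hydrogen transfer from the benzylic, allylic C4–H. A2 has one carbon too many on C2, so a dealkoxycarbonylation follows and C2 is then set by a protonation.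
- Comparison: this route is stronger at C1. The chosen route offers instead the absolute configuration of C2 and C3 from a purchased auxiliary in the ring-forming step, no surplus carbon and a shorter path to the cyclisation substrate.

**Alternative 2:** o-Quinone Diels–Alder. The disconnection is at C1–C8a and C4–C4a, with ring A as the dienophile. The aryl diene A4 would add to the unsubstituted C=C bond of the methoxy-o-quinone A3 under a chiral cationic oxazaborolidine Lewis acid, and tautomerisation would give the catechol A5.
- For: it is the most convergent plan. Ring A arrives with all three oxygens in place and unprotected, and the catalyst sets C1 with the aryl group already attached. On convergence and atom economy it is better than the chosen route.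
- Against: A3 is an unstable o-quinone that dimerises and can react as a heterodiene or a carbodiene. Its unsubstituted C=C bond is β to one carbonyl and vinylogously δ to the other, so the regiochemical sense is not clearly biased. Face discrimination on a 1,2-dione bound to the Lewis acid is uncertain. A5 is a free catechol and a 1,4-dihydronaphthalene, open to oxidation, to aromatisation that destroys C1 and to migration of the double bond. A5 also lacks both one-carbon arms, so C2 and C3 remain to be made as a cis pair anti to the aryl group, which is the problem of alternative 3.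
- Comparison: its key step sets one stereocentre. The chosen key step sets two and brings both arms with it.

**Alternative 3:** Bis-methoxycarbonylation. No ring is formed; the bonds from C2 and C3 to their arms are cut, leaving the alkene A6. Under carbon monoxide in methanol with PdCl2 and CuCl2, a methoxycarbonyl–palladium species would add syn across C2=C3 from the face anti to the C1 aryl group. A second carbonylation and methanolysis would give the cis diester A7.
- For: both arms, their cis relationship and the trans relationship to the aryl group would come in one operation from carbon monoxide. Reduction and hydrogenolysis would finish. In step economy of the endgame it beats the chosen route.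
- Against: it builds no ring and no absolute configuration, so A6 must arrive enantiopure by other means. In the alkylpalladium intermediate the hydrogens on C1 and C4 are within reach, so β-hydride elimination to an unsaturated monoester competes with carbon monoxide insertion. Divalent palladium with CuCl2 can dehydrogenate a 1,4-dihydronaphthalene to the naphthalene, which erases C1, and CuCl2 can chlorinate the electron-rich rings. Facial control rests on a single pseudo-axial aryl group.
- Comparison: the chosen route closes ring B and sets C2 and C3 in one concerted step whose geometry is fixed by the dienophile.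

Key step: step 10

Assumption (remark on the chemistry): compounds 1, 12, 17, 19 and 23 are taken as commercial, and 22 is drawn as the endo adduct; any exo isomer differs only at C1 and converges in step 11.

## Route

Step 1
Reactants: 1 2,3-dihydroxy-4-methoxybenzaldehyde
Product: 2 2,3-bis(benzyloxy)-4-methoxybenzaldehyde
Conditions: BnBr, K2CO3, DMF, 60 °C
Reagents that add atoms: benzyl bromide, BrCc1ccccc1
Why: Williamson ether synthesis on both phenols; warming is needed for the hydroxyl that is hydrogen-bonded to the aldehyde, and no selectivity between the two oxygens is required.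

Step 2
Reactants: 2 2,3-bis(benzyloxy)-4-methoxybenzaldehyde
Product: 4 2,3-bis(benzyloxy)-4-methoxyphenol, via aryl formate 3 (not isolated)
Conditions: mCPBA, CH2Cl2, 0 °C → rt; then K2CO3 (cat.), MeOH, rt
Reagents that add atoms: 3-chloroperoxybenzoic acid, OOC(=O)c1cccc(Cl)c1
Why: Dakin-type Baeyer–Villiger oxidation; the electron-rich aryl group migrates in preference to hydrogen, and the formate is removed by methanolysis.

Step 3
Reactants: 4 2,3-bis(benzyloxy)-4-methoxyphenol
Product: 5 2,3-bis(benzyloxy)-4-methoxyphenyl N-(propan-2-yl)carbamate
Conditions: i-PrNCO, Et3N (cat.), CH2Cl2, rt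
Reagents that add atoms: isopropyl isocyanate, CC(C)N=C=O
Why: Base-catalysed addition of the phenol to the isocyanate gives a secondary carbamate, a strong directing group that can later be removed under mild base.

Step 4
Reactants: 5 2,3-bis(benzyloxy)-4-methoxyphenyl N-(propan-2-yl)carbamate
Product: 9 2,3-bis(benzyloxy)-4-methoxy-6-(trimethylsilyl)phenyl N-(propan-2-yl)carbamate, via N-silyl carbamate 6 (not isolated), via aryllithium 7 (not isolated), via N-silyl C-silyl carbamate 8 (not isolated)
Conditions: TBSOTf, TMEDA, Et2O, 0 °C → rt; n-BuLi, TMEDA, −78 °C; TMSCl, −78 °C → rt; aq. NaHSO4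
Reagents that add atoms: chlorotrimethylsilane, C[Si](C)(C)Cl
Why: Directed ortho-metalation; transient N-silylation masks the N–H, the carbamate then directs lithiation to the only ortho hydrogen (C6), and the aryllithium is silylated; the N-silyl group is lost on acidic work-up.

Step 5
Reactants: 9 2,3-bis(benzyloxy)-4-methoxy-6-(trimethylsilyl)phenyl N-(propan-2-yl)carbamate
Product: 11 2,3-bis(benzyloxy)-4-methoxy-6-(trimethylsilyl)phenyl trifluoromethanesulfonate, via silylphenol 10 (not isolated)
Conditions: DBU, Et2NH, MeCN, 40 °C; then PhNTf2, rt
Reagents that add atoms: N-phenylbis(trifluoromethanesulfonimide), O=S(=O)(N(c1ccccc1)S(=O)(=O)C(F)(F)F)C(F)(F)F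
Why: Deprotonation of the carbamate N–H expels the phenoxide by E1cB loss of isopropyl isocyanate, which diethylamine scavenges as a urea; the phenoxide is triflated in the same flask.

Step 6
Reactants: 11 2,3-bis(benzyloxy)-4-methoxy-6-(trimethylsilyl)phenyl trifluoromethanesulfonate; 12 1,1-dimethoxyethene
Product: 15 4,5-bis(benzyloxy)-3-methoxybicyclo[4.2.0]octa-1,3,5-trien-7-one, via aryne 13 (not isolated), via dimethyl acetal 14 (not isolated)
Conditions: CsF, MeCN, rt; then 1 M HCl, THF, rt
Reagents that add atoms: water, O
Why: Fluoride-induced 1,2-elimination gives the aryne, which undergoes stepwise [2+2] cycloaddition with the ketene acetal; the benzyloxy group beside the triple bond makes the distal aryne carbon the electrophilic one, so the CH2 of 12 bonds there and the acetal carbon closes beside the benzyloxy group; mild acid then hydrolyses the acetal.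

Step 7
Reactants: 15 4,5-bis(benzyloxy)-3-methoxybicyclo[4.2.0]octa-1,3,5-trien-7-one
Product: 16 rac-4,5-bis(benzyloxy)-3-methoxybicyclo[4.2.0]octa-1,3,5-trien-7-ol
Conditions: NaBH4, MeOH, 0 °C
Reagents that add atoms: none
Why: Hydride reduction of the strained ketone, kept cold and quenched with weak acid so that the alkoxide does not open the four-membered ring; the carbinol may be racemic because its stereocentre is lost in step 10.

Step 8
Reactants: 17 furfural
Product: 18 rac-5-hydroxyfuran-2(5H)-one
Conditions: O2, rose bengal (cat.), hν (visible), MeOH, rt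
Reagents that add atoms: oxygen, O=O
Why: Dye-sensitised photooxygenation; singlet oxygen adds [4+2] to the furan and the endoperoxide fragments in methanol with loss of the formyl carbon as methyl formate.

Step 9
Reactants: 18 rac-5-hydroxyfuran-2(5H)-one; 19 (1S,2R,5S)-(+)-menthol
Product: 20 (5S)-5-{[(1S,2R,5S)-5-methyl-2-(propan-2-yl)cyclohexyl]oxy}furan-2(5H)-one
Conditions: camphorsulfonic acid (cat.), toluene, reflux (−H2O); crystallisation from petroleum ether, mother liquor re-equilibrated with acid
Reagents that add atoms: none
Why: Acid-catalysed acetalisation through the cyclic oxocarbenium ion gives both C5 epimers, which interconvert under acid; the (5S) epimer of the (+)-menthyl series should be the crystalline one, so crystallisation with recycling of the mother liquor sets the acetal stereocentre.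

Step 10
Reactants: 16 rac-4,5-bis(benzyloxy)-3-methoxybicyclo[4.2.0]octa-1,3,5-trien-7-ol; 20 (5S)-5-{[(1S,2R,5S)-5-methyl-2-(propan-2-yl)cyclohexyl]oxy}furan-2(5H)-one
Product: 22 (3S,3aS,9S,9aS)-7,8-bis(benzyloxy)-9-hydroxy-6-methoxy-3-{[(1S,2R,5S)-5-methyl-2-(propan-2-yl)cyclohexyl]oxy}-3a,4,9,9a-tetrahydronaphtho[2,3-c]furan-1(3H)-one, via hydroxy-o-quinodimethane 21 (not isolated)
Conditions: 20 (2 equiv), toluene (degassed), 110 °C, sealed tube
Reagents that add atoms: none
Why: Heating opens the cyclobutene of 16 by conrotatory 4π electrocyclic ring opening, paid for by strain release, and the hydroxyl group rotates outward, so only the outward dienol 21 forms and the stereocentre of racemic 16 disappears. Dienol 21 is trapped by 20 in a concerted suprafacial [4+2] cycloaddition that restores aromatic ring A; this is the known thermal benzocyclobutenol opening with Diels–Alder trapping, using a 5-alkoxybutenolide as face-selective dienophile. Ring B is closed intermolecularly by the two new bonds C1–C2 and C3–C4, both formed on the same face of the butenolide. Regiochemistry follows the ortho rule: the unsubstituted methylene terminus of the 1-oxygenated diene bonds to the lactone β-carbon and the hydroxyl-bearing terminus to the α-carbon. C2 and C3 are set together by the face of 20 that is attacked, which must be the one anti to the menthyloxy group on the acetal carbon fixed in step 9, and the cis alkene makes them cis. C1 is set by the endo transition state (lactone carbonyl under the diene, hydroxyl outward), giving the all-cis adduct, but its configuration is not needed because C1 is planarised in step 11. The step therefore needs only facial and regiochemical selectivity, secured by the acetal stereocentre next to the β-carbon and by the dienol oxygen; the excess of 20 should keep bimolecular trapping ahead of tautomerisation of 21 to the o-methylbenzaldehyde.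

Step 11
Reactants: 22 the hydroxy lactone adduct from step 10; 23 2,6-dimethoxyphenol
Product: 25 (3S,3aS,9S,9aR)-7,8-bis(benzyloxy)-9-(4-hydroxy-3,5-dimethoxyphenyl)-6-methoxy-3-{[(1S,2R,5S)-5-methyl-2-(propan-2-yl)cyclohexyl]oxy}-3a,4,9,9a-tetrahydronaphtho[2,3-c]furan-1(3H)-one, via benzylic cation 24 (not isolated)
Conditions: 23 (3 equiv), BF3·OEt2 (0.3 equiv), CH2Cl2, −40 → 0 °C
Reagents that add atoms: none
Why: Friedel–Crafts alkylation; the Lewis acid ionises the C1 carbinol to a cation stabilised by the para methoxy and ortho benzyloxy groups, and the phenol attacks through its carbon para to the hydroxyl group. The arene approaches the face of C1 anti to the lactone carbonyl on C2 of the cis-fused bicycle, which sets C1 trans to C2, and the same isomer is the less crowded one if the addition is reversible.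

Step 12
Reactants: 25 the phenol from step 11
Product: 26 (3S,3aS,9S,9aR)-7,8-bis(benzyloxy)-6-methoxy-3-{[(1S,2R,5S)-5-methyl-2-(propan-2-yl)cyclohexyl]oxy}-9-(3,4,5-trimethoxyphenyl)-3a,4,9,9a-tetrahydronaphtho[2,3-c]furan-1(3H)-one
Conditions: MeI, K2CO3, acetone, 50 °C
Reagents that add atoms: iodomethane, CI
Why: Williamson methylation of the only free phenol; the lactone acetal is stable to carbonate, and the cis ring fusion gives the C2 hydrogen no reason to epimerise.

Step 13
Reactants: 26 the trimethoxyphenyl lactone from step 12
Product: 27 [(1S,2R,3S)-7,8-bis(benzyloxy)-6-methoxy-1-(3,4,5-trimethoxyphenyl)-1,2,3,4-tetrahydronaphthalene-2,3-diyl]dimethanol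
Conditions: LiAlH4, THF, 0 °C → rt
Reagents that add atoms: none
Why: Hydride reduction of the lactone opens it to a hemiacetal alkoxide that collapses to an aldehyde and menthoxide; the aldehyde is reduced faster than it can enolise, so both arms arrive as primary alcohols without loss of configuration at C2 or C3, and the auxiliary is recovered.

Step 14
Reactants: 27 the bis(benzyl ether) diol from step 13
Product: 28 (6S,7R,8S)-6,7-bis(hydroxymethyl)-3-methoxy-8-(3,4,5-trimethoxyphenyl)-5,6,7,8-tetrahydronaphthalene-1,2-diol, which is (1S,2R,3S) in tetralin numbering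
Conditions: H2 (1 atm), 10% Pd/C, EtOAc–MeOH, rt
Reagents that add atoms: none
Why: Hydrogenolysis of the two aryl benzyl ethers; the diarylmethine C–C bonds and the primary alcohols are inert, and the catechol is kept under inert gas after filtration.

## Compound list

1 | 2,3-dihydroxy-4-methoxybenzaldehyde | COc1ccc(C=O)c(O)c1O | starting material
2 | 2,3-bis(benzyloxy)-4-methoxybenzaldehyde | COc1ccc(C=O)c(OCc2ccccc2)c1OCc1ccccc1 | intermediate
3 | 2,3-bis(benzyloxy)-4-methoxyphenyl formate | COc1ccc(OC=O)c(OCc2ccccc2)c1OCc1ccccc1 | intermediate
4 | 2,3-bis(benzyloxy)-4-methoxyphenol | COc1ccc(O)c(OCc2ccccc2)c1OCc1ccccc1 | intermediate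
5 | 2,3-bis(benzyloxy)-4-methoxyphenyl N-(propan-2-yl)carbamate | COc1ccc(OC(=O)NC(C)C)c(OCc2ccccc2)c1OCc1ccccc1 | intermediate
6 | 2,3-bis(benzyloxy)-4-methoxyphenyl N-(tert-butyldimethylsilyl)-N-(propan-2-yl)carbamate | COc1ccc(OC(=O)N(C(C)C)[Si](C)(C)C(C)(C)C)c(OCc2ccccc2)c1OCc1ccccc1 | intermediate
7 | 6-lithio derivative of 6 | [Li]c1cc(OC)c(OCc2ccccc2)c(OCc2ccccc2)c1OC(=O)N(C(C)C)[Si](C)(C)C(C)(C)C | intermediate
8 | 2,3-bis(benzyloxy)-4-methoxy-6-(trimethylsilyl)phenyl N-(tert-butyldimethylsilyl)-N-(propan-2-yl)carbamate | COc1cc([Si](C)(C)C)c(OC(=O)N(C(C)C)[Si](C)(C)C(C)(C)C)c(OCc2ccccc2)c1OCc1ccccc1 | intermediate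
9 | 2,3-bis(benzyloxy)-4-methoxy-6-(trimethylsilyl)phenyl N-(propan-2-yl)carbamate | COc1cc([Si](C)(C)C)c(OC(=O)NC(C)C)c(OCc2ccccc2)c1OCc1ccccc1 | intermediate
10 | 2,3-bis(benzyloxy)-4-methoxy-6-(trimethylsilyl)phenol | COc1cc([Si](C)(C)C)c(O)c(OCc2ccccc2)c1OCc1ccccc1 | intermediate
11 | 2,3-bis(benzyloxy)-4-methoxy-6-(trimethylsilyl)phenyl trifluoromethanesulfonate | COc1cc([Si](C)(C)C)c(OS(=O)(=O)C(F)(F)F)c(OCc2ccccc2)c1OCc1ccccc1 | intermediate
12 | 1,1-dimethoxyethene | C=C(OC)OC | starting material
13 | 3,4-bis(benzyloxy)-5-methoxy-1,2-didehydrobenzene (aryne) | COC1=CC#CC(OCc2ccccc2)=C1OCc1ccccc1 | intermediate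
14 | 4,5-bis(benzyloxy)-3,7,7-trimethoxybicyclo[4.2.0]octa-1,3,5-triene | COc1cc2c(c(OCc3ccccc3)c1OCc1ccccc1)C(OC)(OC)C2 | intermediate
15 | 4,5-bis(benzyloxy)-3-methoxybicyclo[4.2.0]octa-1,3,5-trien-7-one | COc1cc2c(c(OCc3ccccc3)c1OCc1ccccc1)C(=O)C2 | intermediate
16 | rac-4,5-bis(benzyloxy)-3-methoxybicyclo[4.2.0]octa-1,3,5-trien-7-ol | COc1cc2c(c(OCc3ccccc3)c1OCc1ccccc1)C(O)C2 | intermediate
17 | furfural | O=Cc1ccco1 | starting material
18 | rac-5-hydroxyfuran-2(5H)-one | O=C1C=CC(O)O1 | intermediate
19 | (1S,2R,5S)-(+)-menthol | CC(C)[C@H]1CC[C@H](C)C[C@@H]1O | starting material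
20 | (5S)-5-{[(1S,2R,5S)-5-methyl-2-(propan-2-yl)cyclohexyl]oxy}furan-2(5H)-one | O=C1C=C[C@@H](O[C@H]2C[C@@H](C)CC[C@@H]2C(C)C)O1 | intermediate
21 | [2,3-bis(benzyloxy)-4-methoxy-6-methylidenecyclohexa-2,4-dien-1-ylidene]methanol, hydroxyl anti to the methylidene terminus (outward dienol) | O/C=C1/C(=C)C=C(OC)C(OCc2ccccc2)=C1OCc1ccccc1 | intermediate
22 | (3S,3aS,9S,9aS)-7,8-bis(benzyloxy)-9-hydroxy-6-methoxy-3-{[(1S,2R,5S)-5-methyl-2-(propan-2-yl)cyclohexyl]oxy}-3a,4,9,9a-tetrahydronaphtho[2,3-c]furan-1(3H)-one (all-cis at tetralin C1–C3) | COc1cc2c(c(OCc3ccccc3)c1OCc1ccccc1)[C@@H](O)[C@@H](C(=O)O3)[C@@H]([C@H]3O[C@H]4C[C@@H](C)CC[C@@H]4C(C)C)C2 | intermediate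
23 | 2,6-dimethoxyphenol | COc1cccc(OC)c1O | starting material
24 | tetralin C1 (furanone C9) benzylic cation derived from 22 | COc1cc2c(c(OCc3ccccc3)c1OCc1ccccc1)[CH+][C@@H](C(=O)O3)[C@@H]([C@H]3O[C@H]4C[C@@H](C)CC[C@@H]4C(C)C)C2 | intermediate
25 | (3S,3aS,9S,9aR)-7,8-bis(benzyloxy)-9-(4-hydroxy-3,5-dimethoxyphenyl)-6-methoxy-3-{[(1S,2R,5S)-5-methyl-2-(propan-2-yl)cyclohexyl]oxy}-3a,4,9,9a-tetrahydronaphtho[2,3-c]furan-1(3H)-one | COc1cc2c(c(OCc3ccccc3)c1OCc1ccccc1)[C@H](c1cc(OC)c(O)c(OC)c1)[C@@H](C(=O)O3)[C@@H]([C@H]3O[C@H]4C[C@@H](C)CC[C@@H]4C(C)C)C2 | intermediate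
26 | (3S,3aS,9S,9aR)-7,8-bis(benzyloxy)-6-methoxy-3-{[(1S,2R,5S)-5-methyl-2-(propan-2-yl)cyclohexyl]oxy}-9-(3,4,5-trimethoxyphenyl)-3a,4,9,9a-tetrahydronaphtho[2,3-c]furan-1(3H)-one | COc1cc2c(c(OCc3ccccc3)c1OCc1ccccc1)[C@H](c1cc(OC)c(OC)c(OC)c1)[C@@H](C(=O)O3)[C@@H]([C@H]3O[C@H]4C[C@@H](C)CC[C@@H]4C(C)C)C2 | intermediate
27 | [(1S,2R,3S)-7,8-bis(benzyloxy)-6-methoxy-1-(3,4,5-trimethoxyphenyl)-1,2,3,4-tetrahydronaphthalene-2,3-diyl]dimethanol | COc1cc2c(c(OCc3ccccc3)c1OCc1ccccc1)[C@H](c1cc(OC)c(OC)c(OC)c1)[C@@H](CO)[C@@H](CO)C2 | intermediate
28 | (6S,7R,8S)-6,7-bis(hydroxymethyl)-3-methoxy-8-(3,4,5-trimethoxyphenyl)-5,6,7,8-tetrahydronaphthalene-1,2-diol | COc1cc2c(c(O)c1O)[C@H](c1cc(OC)c(OC)c(OC)c1)[C@@H](CO)[C@@H](CO)C2 | target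

## Step count and least certain steps

Total: 14 steps. Longest linear sequence: 12 steps (steps 1–7, then 10–14); the dienophile branch (steps 8 and 9) joins at step 10.

**Step 10 (key step).** The most likely failure is loss of dienol 21 before it meets the dienophile, by proton relay to the o-methylbenzaldehyde tautomer, together with dehydration of the β-hydroxy lactone adduct at 110 °C. Incomplete facial selectivity would show as diastereomers, which the menthyl group makes separable. Fallback, setting out from 16: silylation (TBSCl, imidazole, DMF) gives the tert-butyldimethylsilyl ether of the benzocyclobutenol F1. Heating F1 with 20 in toluene or xylene opens it to the silyloxy-o-quinodimethane F2, which has no hydroxyl proton and cannot tautomerise, and cycloaddition gives the C1 silyl ether of the adduct F3. F3 is taken into the conditions of step 11, where the Lewis acid ionises the benzylic silyl ether to the same cation 24. The route is rejoined at 25.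

**Step 11.** The cation 24 can lose the C2 proton, which is acidified by the lactone carbonyl, and this elimination to the conjugated dihydronaphthalene lactone is not reversed under the conditions. Lesser risks are ionisation of the menthyl acetal and loss of the O8 benzyl group from the cation. Fallback, setting out from 22: reduce first with LiAlH4 to the triol F4, acetylate with Ac2O and pyridine to the triacetate F5, and carry out the Friedel–Crafts reaction with 23 and BF3·OEt2 on F5. The C1 acetate is then the leaving group, C2–H is no longer next to a carbonyl, and the neighbouring C2 acetoxymethyl group can shield the cis face, so the aryl diacetate phenol F6 should form trans. Methylation with MeI and K2CO3 gives the trimethoxyphenyl diacetate F7, and K2CO3 in MeOH removes the acetates. The route is rejoined at 27.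

**Step 6.** Capture of the aryne by the ketene acetal may be slow relative to fluoride-driven side reactions (protodesilylation of 11, aryne self-reaction), and the zwitterion formed after the first bond may transfer a proton instead of closing the ring. Fallback, setting out from 4: iodination ortho to the hydroxyl group (I2, morpholine) gives the 6-iodophenol F8, and Tf2O with pyridine gives the iodoaryl triflate F9. Treating F9 with n-BuLi at −78 °C in THF in the presence of 1-(tert-butyldimethylsilyloxy)-1-methoxyethene generates aryne 13 by halogen–lithium exchange and loss of triflate at low temperature. The more nucleophilic ketene silyl acetal traps it as the mixed silyl methyl acetal F10, and aqueous HF in MeCN hydrolyses F10. The route is rejoined at 15.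

**Step 4.** The base may deprotonate a benzylic O–CH2 group, leading to 1,2-Wittig rearrangement, or the C5 position beside the methoxy group, and silylation may be incomplete. Fallback, setting out from 4: bromination with NBS goes ortho to the hydroxyl group, because the para position is occupied, and gives the 6-bromophenol F11. Hexamethyldisilazane converts F11 into the aryl trimethylsilyl ether F12. Treating F12 with n-BuLi at −78 °C brings about bromine–lithium exchange and a 1,3 O→C silyl shift (retro-Brook rearrangement) to the lithium salt of 10, which is triflated with Tf2O. The route is rejoined at 11.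

## Further compounds

F1 | step 10 | rac-{[4,5-bis(benzyloxy)-3-methoxybicyclo[4.2.0]octa-1,3,5-trien-7-yl]oxy}(tert-butyl)dimethylsilane | COc1cc2c(c(OCc3ccccc3)c1OCc1ccccc1)C(O[Si](C)(C)C(C)(C)C)C2
F2 | step 10 | silyloxy-o-quinodimethane, tert-butyldimethylsilyl ether of 21 with the silyloxy group outward | CC(C)(C)[Si](C)(C)O/C=C1/C(=C)C=C(OC)C(OCc2ccccc2)=C1OCc1ccccc1
F3 | step 10 | (3S,3aS,9S,9aS)-7,8-bis(benzyloxy)-9-[(tert-butyldimethylsilyl)oxy]-6-methoxy-3-{[(1S,2R,5S)-5-methyl-2-(propan-2-yl)cyclohexyl]oxy}-3a,4,9,9a-tetrahydronaphtho[2,3-c]furan-1(3H)-one | COc1cc2c(c(OCc3ccccc3)c1OCc1ccccc1)[C@@H](O[Si](C)(C)C(C)(C)C)[C@@H](C(=O)O3)[C@@H]([C@H]3O[C@H]4C[C@@H](C)CC[C@@H]4C(C)C)C2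
F4 | step 11 | (1S,2R,3S)-7,8-bis(benzyloxy)-2,3-bis(hydroxymethyl)-6-methoxy-1,2,3,4-tetrahydronaphthalen-1-ol | COc1cc2c(c(OCc3ccccc3)c1OCc1ccccc1)[C@@H](O)[C@@H](CO)[C@@H](CO)C2
F5 | step 11 | [(1S,2R,3S)-1-acetoxy-7,8-bis(benzyloxy)-6-methoxy-1,2,3,4-tetrahydronaphthalene-2,3-diyl]bis(methylene) diacetate | COc1cc2c(c(OCc3ccccc3)c1OCc1ccccc1)[C@@H](OC(C)=O)[C@@H](COC(C)=O)[C@@H](COC(C)=O)C2
F6 | step 11 | [(1S,2R,3S)-7,8-bis(benzyloxy)-1-(4-hydroxy-3,5-dimethoxyphenyl)-6-methoxy-1,2,3,4-tetrahydronaphthalene-2,3-diyl]bis(methylene) diacetate | COc1cc2c(c(OCc3ccccc3)c1OCc1ccccc1)[C@H](c1cc(OC)c(O)c(OC)c1)[C@@H](COC(C)=O)[C@@H](COC(C)=O)C2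
F7 | step 11 | [(1S,2R,3S)-7,8-bis(benzyloxy)-6-methoxy-1-(3,4,5-trimethoxyphenyl)-1,2,3,4-tetrahydronaphthalene-2,3-diyl]bis(methylene) diacetate | COc1cc2c(c(OCc3ccccc3)c1OCc1ccccc1)[C@H](c1cc(OC)c(OC)c(OC)c1)[C@@H](COC(C)=O)[C@@H](COC(C)=O)C2
F8 | step 6 | 2,3-bis(benzyloxy)-6-iodo-4-methoxyphenol | COc1cc(I)c(O)c(OCc2ccccc2)c1OCc1ccccc1
F9 | step 6 | 2,3-bis(benzyloxy)-6-iodo-4-methoxyphenyl trifluoromethanesulfonate | COc1cc(I)c(OS(=O)(=O)C(F)(F)F)c(OCc2ccccc2)c1OCc1ccccc1
F10 | step 6 | rac-{[4,5-bis(benzyloxy)-3,7-dimethoxybicyclo[4.2.0]octa-1,3,5-trien-7-yl]oxy}(tert-butyl)dimethylsilane | COc1cc2c(c(OCc3ccccc3)c1OCc1ccccc1)C(OC)(O[Si](C)(C)C(C)(C)C)C2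
F11 | step 4 | 2,3-bis(benzyloxy)-6-bromo-4-methoxyphenol | COc1cc(Br)c(O)c(OCc2ccccc2)c1OCc1ccccc1
F12 | step 4 | [2,3-bis(benzyloxy)-6-bromo-4-methoxyphenoxy]trimethylsilane | COc1cc(Br)c(O[Si](C)(C)C)c(OCc2ccccc2)c1OCc1ccccc1
A1 | alternative 1 | dimethyl 2-iodo-2-{(S)-[2,3-bis(benzyloxy)-4-methoxy-6-(prop-2-en-1-yl)phenyl](3,4,5-trimethoxyphenyl)methyl}propanedioate | COc1cc(CC=C)c(c(OCc2ccccc2)c1OCc1ccccc1)[C@H](c1cc(OC)c(OC)c(OC)c1)C(I)(C(=O)OC)C(=O)OC
A2 | alternative 1 | 7,8-bis(benzyloxy)-6-methoxy-1-(3,4,5-trimethoxyphenyl)tetralin with a cis-fused γ-lactone (carbonyl on C2, O–CH2 on C3, trans to the aryl group) and a methoxycarbonyl group on C2 | COc1cc2c(c(OCc3ccccc3)c1OCc1ccccc1)[C@H](c1cc(OC)c(OC)c(OC)c1)[C@@](C(=O)OC)(C(=O)O3)[C@@H](C3)C2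
A3 | alternative 2 | 3-methoxycyclohexa-3,5-diene-1,2-dione (3-methoxy-o-benzoquinone) | COC1=CC=CC(=O)C1=O
A4 | alternative 2 | (E)-1-(3,4,5-trimethoxyphenyl)buta-1,3-diene | C=C/C=C/c1cc(OC)c(OC)c(OC)c1
A5 | alternative 2 | (1S)-6-methoxy-1-(3,4,5-trimethoxyphenyl)-1,4-dihydronaphthalene-7,8-diol (tetralin numbering) | COc1cc2c(c(O)c1O)[C@H](c1cc(OC)c(OC)c(OC)c1)C=CC2
A6 | alternative 3 | (1S)-7,8-bis(benzyloxy)-6-methoxy-1-(3,4,5-trimethoxyphenyl)-1,4-dihydronaphthalene | COc1cc2c(c(OCc3ccccc3)c1OCc1ccccc1)[C@H](c1cc(OC)c(OC)c(OC)c1)C=CC2
A7 | alternative 3 | dimethyl (1S,2R,3S)-7,8-bis(benzyloxy)-6-methoxy-1-(3,4,5-trimethoxyphenyl)-1,2,3,4-tetrahydronaphthalene-2,3-dicarboxylate | COc1cc2c(c(OCc3ccccc3)c1OCc1ccccc1)[C@H](c1cc(OC)c(OC)c(OC)c1)[C@@H](C(=O)OC)[C@@H](C(=O)OC)C2
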